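A fractional order in Cat is easy to believe and risky to carry: it reads like a property of the catalyst, yet the same readings also arise from a rate of which one part owes nothing to Cat.

| setting | west | south-west | south-east | north-east | east |
|---|---|---|---|---|---|
| Sub | 80.0 mM | 48.0 mM | 120 mM | 80.0 mM | 80.0 mM |
| Cat | 6.40 mM | 6.40 mM | 6.40 mM | 3.20 mM | 1.80 mM |
| time |  |  |  |  | 21 min |

- west run (time / min: [Prd] / mM): 2.6: 3.83; 5.2: 7.99; 7.9: 12.34; 10: 15.72; 13: 20.50; 16: 25.10; 18: 28.06; 21: 32.55
- south-west run (time / min: [Prd] / mM): 2.6: 3.25; 5.2: 6.96; 7.9: 10.60; 10: 13.10; 13: 16.46; 16: 20.53; 18: 22.61; 21: 25.70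
- south-east run (time / min: [Prd] / mM): 2.6: 4.58; 5.2: 8.83; 7.9: 13.72; 10: 17.38; 13: 22.40; 16: 27.52; 18: 31.15; 21: 35.85
- north-east run (time / min: [Prd] / mM): 2.6: 2.39; 5.2: 5.35; 7.9: 8.56; 10: 10.17; 13: 13.23; 16: 16.35; 18: 18.01; 21: 21.16

(each reading ± 0.2 mM)

- the exponent of [Cat] in the starting rate at the charge of the west run (at the point where two percent of the Sub have become Prd)
- the exponent of [Sub] in the starting rate at the charge of the west run (at the point where two percent of the Sub have become Prd) (one fixed amount of Prd, the same in the runs compared)
- the south-west run starts with 32.0 mM less of Sub than the west run, and with no Prd. Compared where both hold the same amount of Sub, once fifteen percent of what the south-west run was charged with has turned into Prd, is the south-west run faster, slower or alike (within a tenth)?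
- Prd in the east run at 21 min, as a share of the Sub charged

- Overall: Sub -> Prd, with Cat as catalyst.
- Constant volume, constant temperature.
- A reading of a species includes what of it is bound.
- An order is taken over about fifteen percent of the charge, up and down.

The east run holds less Cat than any earlier run, so I took two ways to its Prd at 21 min, both from the last readings of the west and north-east runs, which were charged with the same Sub and with different Cat. The first treats the Cat dependence as a power: those two readings give an exponent of 0.621, which carried down from the north-east run gives 14.8 mM, or 18.5% of the charge.

The second draws a straight line through the same two readings and runs it back to no Cat. I called the intercept the Cat-free yield, the Prd that 80.0 mM of Sub makes in 21 min with no Cat, the uncatalysed background: 9.77 mM, with a scatter near 0.447 mM. This way gives the east run 16.2 mM, or 20.2%, more than the power gives.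

The two ways part, and both pass through both readings, so I looked at the Sub runs. With the Cat-free yield taken in proportion to Sub, the remainders at 21 min are 19.8 mM, 22.8 mM and 21.2 mM for the south-west, west and south-east runs. From the south-west to the south-east run, Sub rises by a factor of 2.50 and the remainder by a factor of 1.07. I read that as favouring the line, so I committed to 20.2%.

The forecast differed from me: 18.4% for the east run, with 0.6 for the Cat order, 0.24 for the Sub order, and alike for the comparison at equal Sub. Its ground for the Cat order was: “This suggests a monomer–dimer resting catalyst, with the order drifting toward 1 at low Cat.”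

The east run gave 19.9%, and the other answers were 0.65, 0.25 and alike.

    Cat + Sub ⇌ Cat.Sub (23.34 M⁻¹ min⁻¹, 0.5862 min⁻¹)
    Cat.Sub → Prd + Cat (0.4788 min⁻¹)
    Cat.Sub + Sub ⇌ Cat.Sub2, settled at all times (11.90 M⁻¹)
    Sub → Prd (0.005964 min⁻¹)

A power-law fit left a root mean square residual of 1.8 in units of the scatter. With the Cat-free yield taken off, the Prd left at 21 min over the Cat charged is 3.42 in the east run, against 3.56 in the west run. In the south-east run, Prd came to a quarter of the Sub charged, 30.0 mM, at 17.4 min, and the Cat-free yield scaled in proportion to that run's Sub and to that time comes to 12.1 mM.

All runs come from a simulation from invented constants; scatter was added.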